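**Plan**

1. Retrosynthesis: the five phenol benzyl ethers come off last. The strategic cut is the C3–C3'' bond, the central bond of the 1,4-diketone C4(=O)–C3–C3''–C4''(=O) that links the two rings C. Each flavanone is then cut at its C2–aryl bond back to one common chromone, and the chromone back to phloroacetophenone.
2. Enabling feature: C3 and C3'' are the α-carbons of the two ring-C aryl ketones, each next to a C2 stereocentre carrying an aryl group, and both halves share the (2S,3R) pattern. Two enol ethers of (2S)-flavanones can therefore be joined oxidatively head to head, as in the presumed biosynthesis by union of two C3 radicals.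
3. Forward: ring A is bought, ring C is closed as the 4-pyranone, the ring-B aryl groups are added to C2 in two separate runs, the two flavanones are tied through their C4 oxygens by a temporary iPr2Si bridge, the C3–C3'' bond is formed by oxidation, and the benzyl groups are removed.
4. Stereochemistry: C2 and C2'' come from catalyst control in the rhodium-catalysed 1,4-addition. C3 and C3'' come from substrate control in the coupling: bond formation anti to each C2 aryl group gives 2,3-trans in both rings, which with two (2S) partners can only be 3R,3''R and is also the expected thermodynamic arrangement.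

Key step: step 6

Assumption: the (S)-configured biaryl bisphosphine is taken to give the (2S)-flavanone, by analogy with the sense of the same rhodium-catalysed addition to 2-cyclohexenone; should the sense be opposite for the chromone, the (R)-ligand is used instead.

**Route**

Step 1
Reactants: 1 2',4',6'-trihydroxyacetophenone; 2 benzyl bromide
Product: 3 1-[2,4-bis(benzyloxy)-6-hydroxyphenyl]ethanone
Conditions: BnBr (2.1 equiv), K2CO3 (2.2 equiv), DMF, 0 °C to rt
Reagents that add atoms: benzyl bromide (2), BrCc1ccccc1
Why: Williamson ether synthesis in which the para hydroxyl and one ortho hydroxyl are alkylated, while the remaining ortho hydroxyl is held in a hydrogen bond to the ketone and is the least nucleophilic, so two equivalents of benzyl bromide should stop at the bis-ether.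

Step 2
Reactants: 3 1-[2,4-bis(benzyloxy)-6-hydroxyphenyl]ethanone; 4 N,N-dimethylformamide dimethyl acetal
Product: 6 5,7-bis(benzyloxy)-4H-chromen-4-one, via enaminone 5 (not isolated)
Conditions: Me2NCH(OMe)2 (2 equiv), toluene, 100 °C; concentrate; then conc. HCl, CH2Cl2, rt
Reagents that add atoms: N,N-dimethylformamide dimethyl acetal (4), COC(OC)N(C)C
Why: Enaminone chromone synthesis, in which the methyl ketone condenses with the amide acetal and, on acidification, the free phenol adds to the enaminone β-carbon (6-endo-trig) with loss of dimethylamine to close ring C as the 4-pyranone.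

Step 3
Reactants: 6 5,7-bis(benzyloxy)-4H-chromen-4-one; 7 (4-methoxyphenyl)boronic acid
Product: 8 (2S)-5,7-bis(benzyloxy)-2-(4-methoxyphenyl)-2,3-dihydro-4H-chromen-4-one
Conditions: 7 (3 equiv), [Rh(OH)(C8H12)]2 (3 mol %, C8H12 = 1,5-cyclooctadiene), (S)-MeO-F12-BIPHEP (6.6 mol %; (S)-6,6'-dimethoxy-2,2'-bis[bis(3,4,5-trifluorophenyl)phosphino]biphenyl), toluene/H2O 50:1, 40 °C
Reagents that add atoms: (4-methoxyphenyl)boronic acid (7), COc1ccc(B(O)O)cc1
Why: Hayashi–Miyaura asymmetric 1,4-addition to a chromone, in which an aryl complex of monovalent rhodium adds to C2 on the face chosen by the chiral bisphosphine and the rhodium enolate is protonated, the electron-poor ligand and the near-neutral medium serving to prevent ring opening to the chalcone, so the C2 stereocentre (S) is set by the catalyst and kept.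

Step 4
Reactants: 6 5,7-bis(benzyloxy)-4H-chromen-4-one; 9 [4-(benzyloxy)phenyl]boronic acid
Product: 10 (2S)-5,7-bis(benzyloxy)-2-[4-(benzyloxy)phenyl]-2,3-dihydro-4H-chromen-4-one
Conditions: 9 (3 equiv), [Rh(OH)(C8H12)]2 (3 mol %), (S)-MeO-F12-BIPHEP (6.6 mol %), toluene/H2O 50:1, 40 °C
Reagents that add atoms: [4-(benzyloxy)phenyl]boronic acid (9), OB(O)c1ccc(OCc2ccccc2)cc1
Why: The same Hayashi–Miyaura asymmetric 1,4-addition on the common chromone, with the same catalyst-controlled facial selectivity setting C2'' as (S).

Step 5
Reactants: 8 (2S)-5,7-bis(benzyloxy)-2-(4-methoxyphenyl)-2,3-dihydro-4H-chromen-4-one; 10 (2S)-5,7-bis(benzyloxy)-2-[4-(benzyloxy)phenyl]-2,3-dihydro-4H-chromen-4-one; 11 diisopropylsilyl bis(trifluoromethanesulfonate)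
Product: 13 unsymmetrical diisopropylsilyl bis-enol ether bridging the C4 oxygens of the two (2S)-flavanones, via silyl triflate 12 (not isolated)
Conditions: iPr2Si(OTf)2 (1.05 equiv), Et3N (4 equiv), CH2Cl2, −78 °C, slow addition of 8, to 0 °C; then 10 (1.0 equiv), 0 °C to rt; NaHCO3 work-up, used crude
Reagents that add atoms: diisopropylsilyl bis(trifluoromethanesulfonate) (11), CC(C)[Si](OS(=O)(=O)C(F)(F)F)(OS(=O)(=O)C(F)(F)F)C(C)C
Why: Soft enolisation (silyl triflate and tertiary amine) carried out twice on one silicon atom, the bis-triflate being far more electrophilic than the mono-enoxysilyl triflate 12 so that 8 should add once before 10 displaces the second triflate, and since no metal enolate is formed, ring C should not open by β-elimination and C2 and C2'' should keep their configuration.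

Step 6
Reactants: 13 unsymmetrical diisopropylsilyl bis-enol ether
Product: 14 (2S,3R)-5,7-bis(benzyloxy)-3-{(2S,3R)-5,7-bis(benzyloxy)-2-[4-(benzyloxy)phenyl]-4-oxochroman-3-yl}-2-(4-methoxyphenyl)chroman-4-one
Conditions: (NH4)2Ce(NO3)6 (2.2 equiv), NaHCO3 (5 equiv), MeCN/EtCN/CH2Cl2, −30 °C; aqueous work-up
Reagents that add atoms: none
Why: One-electron oxidation of one electron-rich 4-silyloxy-2H-chromene (the C3=C4 enol ether) by tetravalent cerium gives a radical cation whose C3 attacks C3'' of the second enol ether, held within reach by the O–Si–O bridge between the two C4 oxygens; a second one-electron oxidation and loss of the silicon bridge on work-up release the 1,4-diketone C4(=O)–C3–C3''–C4''(=O). The closest known reaction type is the oxidative coupling of unsymmetrical silyl bis-enol ethers of cyclic aryl ketones such as 1-tetralone with (NH4)2Ce(NO3)6. The only ring closed is the temporary seven-membered 1,3-dioxa-2-silacycloheptane ring, formed in a 7-endo-trig mode and opened again when silicon is lost, so no ring of the target is made here. C3 and C3'' are set by substrate control: each new bond forms on the enol ether face opposite to the C2 aryl group, giving the 2,3-trans relation in both rings C, and because both flavanones are (2S) this anti/anti pairing is the homochiral, twofold-symmetric mode that such tethered bis-enol ethers of cyclic ketones are expected to favour, leading to (3R,3''R). The step needs cross- over homo-coupling, which the tether secures, and C–C bond formation faster than loss of H-2 from the radical cation (which would lead to a flavone), for which the intramolecular closure, the low temperature and the weak heterogeneous base are chosen. The all-trans product should also be the thermodynamic isomer, since C3 and C3'' are enolisable while C2 and C2'' are not touched.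

Step 7
Reactants: 14 pentabenzyl ether of the target
Product: 15 (2S,3R)-5,7-dihydroxy-3-[(2S,3R)-5,7-dihydroxy-2-(4-hydroxyphenyl)-4-oxo-3,4-dihydro-2H-chromen-3-yl]-2-(4-methoxyphenyl)-2,3-dihydro-4H-chromen-4-one (CNP0196568.1)
Conditions: H2 (1 atm), 10% Pd/C, THF/MeOH 1:1, rt
Reagents that add atoms: none
Why: Catalytic hydrogenolysis of aryl benzyl ethers under neutral conditions should remove all five benzyl groups while the aryl methyl ether, the two ring-C ketones and the four stereocentres (no acid or base present) stay intact.

**Compound list**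

1 | 2',4',6'-trihydroxyacetophenone | CC(=O)c1c(O)cc(O)cc1O | starting material
2 | benzyl bromide | BrCc1ccccc1 | starting material
3 | 1-[2,4-bis(benzyloxy)-6-hydroxyphenyl]ethanone | CC(=O)c1c(O)cc(OCc2ccccc2)cc1OCc1ccccc1 | intermediate
4 | N,N-dimethylformamide dimethyl acetal | COC(OC)N(C)C | starting material
5 | (E)-1-[2,4-bis(benzyloxy)-6-hydroxyphenyl]-3-(dimethylamino)prop-2-en-1-one | CN(C)/C=C/C(=O)c1c(O)cc(OCc2ccccc2)cc1OCc1ccccc1 | intermediate
6 | 5,7-bis(benzyloxy)-4H-chromen-4-one | O=c1ccoc2cc(OCc3ccccc3)cc(OCc3ccccc3)c12 | intermediate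
7 | (4-methoxyphenyl)boronic acid | COc1ccc(B(O)O)cc1 | starting material
8 | (2S)-5,7-bis(benzyloxy)-2-(4-methoxyphenyl)-2,3-dihydro-4H-chromen-4-one | COc1ccc([C@H]2Oc3cc(OCc4ccccc4)cc(OCc4ccccc4)c3C(=O)C2)cc1 | intermediate
9 | [4-(benzyloxy)phenyl]boronic acid | OB(O)c1ccc(OCc2ccccc2)cc1 | starting material
10 | (2S)-5,7-bis(benzyloxy)-2-[4-(benzyloxy)phenyl]-2,3-dihydro-4H-chromen-4-one | c1ccc(COc2ccc([C@H]3Oc4cc(OCc5ccccc5)cc(OCc5ccccc5)c4C(=O)C3)cc2)cc1 | intermediate
11 | diisopropylsilyl bis(trifluoromethanesulfonate) | CC(C)[Si](OS(=O)(=O)C(F)(F)F)(OS(=O)(=O)C(F)(F)F)C(C)C | starting material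
12 | {[(2S)-5,7-bis(benzyloxy)-2-(4-methoxyphenyl)-2H-chromen-4-yl]oxy}di(propan-2-yl)silyl trifluoromethanesulfonate | COc1ccc([C@@H]2C=C(O[Si](C(C)C)(C(C)C)OS(=O)(=O)C(F)(F)F)c3c(OCc4ccccc4)cc(OCc4ccccc4)cc3O2)cc1 | intermediate
13 | {[(2S)-5,7-bis(benzyloxy)-2-(4-methoxyphenyl)-2H-chromen-4-yl]oxy}{[(2S)-5,7-bis(benzyloxy)-2-[4-(benzyloxy)phenyl]-2H-chromen-4-yl]oxy}di(propan-2-yl)silane | COc1ccc([C@@H]2C=C(O[Si](C(C)C)(C(C)C)OC3=C[C@@H](c4ccc(OCc5ccccc5)cc4)Oc4cc(OCc5ccccc5)cc(OCc5ccccc5)c43)c3c(OCc4ccccc4)cc(OCc4ccccc4)cc3O2)cc1 | intermediate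
14 | (2S,3R)-5,7-bis(benzyloxy)-3-{(2S,3R)-5,7-bis(benzyloxy)-2-[4-(benzyloxy)phenyl]-4-oxochroman-3-yl}-2-(4-methoxyphenyl)chroman-4-one | COc1ccc([C@H]2Oc3cc(OCc4ccccc4)cc(OCc4ccccc4)c3C(=O)[C@@H]2[C@H]2C(=O)c3c(OCc4ccccc4)cc(OCc4ccccc4)cc3O[C@@H]2c2ccc(OCc3ccccc3)cc2)cc1 | intermediate
15 | (2S,3R)-5,7-dihydroxy-3-[(2S,3R)-5,7-dihydroxy-2-(4-hydroxyphenyl)-4-oxo-3,4-dihydro-2H-chromen-3-yl]-2-(4-methoxyphenyl)-2,3-dihydro-4H-chromen-4-one | COc1ccc([C@H]2Oc3cc(O)cc(O)c3C(=O)[C@@H]2[C@H]2C(=O)c3c(O)cc(O)cc3O[C@@H]2c2ccc(O)cc2)cc1 | target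

**Step count**

Total: 7 steps. Longest linear sequence: 6 steps (steps 1, 2, 3, 5, 6, 7 from compound 1; the branch through step 4 is equally long).

**Steps most likely to fail**

Step 6. The radical cation may lose H-2 faster than it forms the C–C bond, so ring C is dehydrogenated towards a flavone. The seven-membered transition state may also fail to place both C2 aryl groups anti, giving poor facial selectivity at C3 or C3''. The fallback drops the tether and the radical cation, sets out from 8 and 10, and returns at 14. Flavanone 8 is converted with Me3SiOTf/Et3N (CH2Cl2, 0 °C) into the trimethylsilyl enol ether F1. Bromination of F1 with N-bromosuccinimide in THF at −78 °C, anti to the aryl group, should give the trans-3-bromoflavanone F2. Flavanone 10 is converted in the same way into the trimethylsilyl enol ether F3. F2 and F3 are then joined by visible-light photoredox alkylation of a silyl enol ether with an α-bromoketone (Ir(C11H8N)3, tris(2-phenylpyridinato)iridium, 1 mol %, blue LED, MeCN, rt). The planar C3 radical from F2 should add to C3'' of F3 with both bonds forming anti to the C2 aryl groups, and oxidation of the α-silyloxy radical with loss of the silyl group should give 14. Cross-selectivity here comes from the different roles of the partners, not from a tether. Any 2,3-cis isomer could be equilibrated to the trans isomer with a trace of acid.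

Step 5. The two enol ethers may scramble on silicon to give the two symmetrical bis-enol ethers, the second silylation at the peri-hindered C4 oxygen may be incomplete, or the bis-enol ether may hydrolyse during isolation. The fallback builds the bridge stepwise from preformed enolates, sets out from 8 and 10, and returns at 13. Flavanone 8 is deprotonated with LiN(SiMe3)2 in THF at −78 °C to the lithium enolate F4, which is run at once into a large excess of iPr2SiCl2 to give the chloro(diisopropyl)silyl enol ether F5. Excess silane is removed under vacuum. The lithium enolate F6, made from 10 with the same base at −78 °C, is then added to F5 to give 13. The low temperature throughout is needed so that the enolates do not open ring C by β-elimination of the phenoxide.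

Step 3. Addition to the electron-rich, vinylogous-ester-like chromone may be slow, so protodeboronation of the boronic acid competes. The enantiomeric purity may also erode through ring opening and reclosure of the flavanone. The fallback uses the chalcone route with resolution, sets out from 3, and returns at 8. Claisen–Schmidt condensation of 3 with 4-methoxybenzaldehyde (KOH, EtOH, rt) should give the 2'-hydroxychalcone F7. Oxa-Michael cyclisation of F7 (NaOAc, EtOH, reflux) should give the racemic flavanone F8. Preparative chromatography of F8 on a chiral stationary phase delivers 8, and the unwanted enantiomer can be racemised with base and recycled.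

**Further compounds**

F1 | step 6 | (2S)-5,7-bis(benzyloxy)-2-(4-methoxyphenyl)-4-(trimethylsilyloxy)-2H-chromene | COc1ccc([C@@H]2C=C(O[Si](C)(C)C)c3c(OCc4ccccc4)cc(OCc4ccccc4)cc3O2)cc1
F2 | step 6 | (2R,3R)-5,7-bis(benzyloxy)-3-bromo-2-(4-methoxyphenyl)chroman-4-one (2,3-trans) | COc1ccc([C@H]2Oc3cc(OCc4ccccc4)cc(OCc4ccccc4)c3C(=O)[C@@H]2Br)cc1
F3 | step 6 | (2S)-5,7-bis(benzyloxy)-2-[4-(benzyloxy)phenyl]-4-(trimethylsilyloxy)-2H-chromene | C[Si](C)(C)OC1=C[C@@H](c2ccc(OCc3ccccc3)cc2)Oc2cc(OCc3ccccc3)cc(OCc3ccccc3)c21
F4 | step 5 | lithium (2S)-5,7-bis(benzyloxy)-2-(4-methoxyphenyl)-2H-chromen-4-olate | COc1ccc([C@@H]2C=C([O-])c3c(OCc4ccccc4)cc(OCc4ccccc4)cc3O2)cc1.[Li+]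
F5 | step 5 | (2S)-5,7-bis(benzyloxy)-4-{[chloro(diisopropyl)silyl]oxy}-2-(4-methoxyphenyl)-2H-chromene | COc1ccc([C@@H]2C=C(O[Si](Cl)(C(C)C)C(C)C)c3c(OCc4ccccc4)cc(OCc4ccccc4)cc3O2)cc1
F6 | step 5 | lithium (2S)-5,7-bis(benzyloxy)-2-[4-(benzyloxy)phenyl]-2H-chromen-4-olate | [Li+].[O-]C1=C[C@@H](c2ccc(OCc3ccccc3)cc2)Oc2cc(OCc3ccccc3)cc(OCc3ccccc3)c21
F7 | step 3 | (E)-1-[2,4-bis(benzyloxy)-6-hydroxyphenyl]-3-(4-methoxyphenyl)prop-2-en-1-one | COc1ccc(/C=C/C(=O)c2c(O)cc(OCc3ccccc3)cc2OCc2ccccc2)cc1
F8 | step 3 | racemic 5,7-bis(benzyloxy)-2-(4-methoxyphenyl)chroman-4-one | COc1ccc(C2CC(=O)c3c(OCc4ccccc4)cc(OCc4ccccc4)cc3O2)cc1
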